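**Plan**
1. Retrosynthesis: the O1–C2 bond of the 2H-pyran is cut first (ring closure of an open-chain styryl tertiary carbinol), then the C4–C4a aryl–vinyl bond (Heck coupling), the Cα=Cβ bond of the cinnamoyl group (aldol condensation) and the C–O bond of the side-chain carbinol (ene oxidation of linalool).
2. Enabling feature: the ring O1–C2–C3=C4–C4a=C8a is the closed valence tautomer of a 1-oxatriene. C2 is tertiary, allylic to C3=C4 and conjugated through C4 to an arene with oxygen on both ortho carbons (C8a, C5), so a hydroxyl on C2 ionises to an O-protonated vinyl ortho-quinone methide that closes again at O1–C2.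
3. Forward: 2',4',5'-trihydroxyacetophenone → bis-MOM ether → C3'-iodide → chalcone → free iodo-triol; linalool → 1,5-diene-3,7-diol; Heck coupling joins the two; the pyran ring closes last and gives the target with no protecting group left.
4. Stereochemistry: the only stereocentre, C2 (S), is set in the ring closure by the chiral counter-anion of a contact ion pair. The three (E)-alkenes come from the aldol dehydration, the ene reaction and the Heck β-hydride elimination; the Heck alkene becomes the ring alkene C3=C4.

Key step: step 7

Remark: 2',4',5'-trihydroxyacetophenone, benzaldehyde and (±)-linalool are taken as purchased; racemic linalool suffices because its carbinol carbon is the one ionised in step 7, and since the sense of induction of the chiral acid cannot be predicted, the catalyst antipode is fixed by a pilot run.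

Step 1
Reactants: 1 1-(2,4,5-trihydroxyphenyl)ethanone (2',4',5'-trihydroxyacetophenone)
Product: 2 1-[2-hydroxy-4,5-bis(methoxymethoxy)phenyl]ethanone
Conditions: MOMCl (2.2 equiv), K2CO3, acetone, 0 °C to rt, Ar
Reagents that add atoms: chloromethyl methyl ether, COCCl
Why: Williamson-type O-alkylation in which the 4'- and 5'-hydroxyls are etherified while the 2'-hydroxyl, held in a hydrogen bond to the acetyl carbonyl, stays free; the MOM ethers shield the air-sensitive hydroxyquinol in the basic aldol step.

Step 2
Reactants: 2 1-[2-hydroxy-4,5-bis(methoxymethoxy)phenyl]ethanone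
Product: 3 1-[2-hydroxy-3-iodo-4,5-bis(methoxymethoxy)phenyl]ethanone
Conditions: NIS (1.05 equiv), DMF, 0 °C to rt, dark
Reagents that add atoms: N-iodosuccinimide, O=C1CCC(=O)N1I
Why: Electrophilic aromatic iodination at C3', the only free position ortho to the free 2'-hydroxyl (its para position carries OMOM) and flanked by two oxygen donors, whereas C6' is deactivated by the adjacent acetyl group; no acid is present, so the MOM ethers survive.

Step 3
Reactants: 3 1-[2-hydroxy-3-iodo-4,5-bis(methoxymethoxy)phenyl]ethanone; 4 benzaldehyde
Product: 6 (2E)-1-[2-hydroxy-3-iodo-4,5-bis(methoxymethoxy)phenyl]-3-phenylprop-2-en-1-one, via aldol adduct 5 (not isolated)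
Conditions: KOH (50% aq.), EtOH, 0 °C to rt
Reagents that add atoms: none
Why: Claisen–Schmidt aldol condensation in which the methyl ketone enolate adds to benzaldehyde and the aldol loses water by E1cB to the conjugated (E)-enone; MOM ethers and the aryl iodide are inert to aqueous-alcoholic KOH.

Step 4
Reactants: 6 (2E)-1-[2-hydroxy-3-iodo-4,5-bis(methoxymethoxy)phenyl]-3-phenylprop-2-en-1-one
Product: 7 (2E)-1-(2,4,5-trihydroxy-3-iodophenyl)-3-phenylprop-2-en-1-one
Conditions: 3 M HCl (aq.), MeOH, 50 °C, Ar
Reagents that add atoms: none
Why: Acid-catalysed acetal exchange of both MOM ethers with methanol, placed before the Heck coupling because no acid can be used once the ionisable carbinol is present; the aryl iodide and the (E)-enone should tolerate brief warm dilute acid, and the hydroxyquinol is not oxidised under acidic, degassed conditions.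

Step 5
Reactants: 8 (±)-linalool (3,7-dimethylocta-1,6-dien-3-ol)
Product: 10 (5E)-3,7-dimethylocta-1,5-diene-3,7-diol (racemic), via allylic hydroperoxide 9 (not isolated)
Conditions: O2, rose bengal (cat.), visible light, MeOH, 0 °C; then PPh3, 0 °C to rt
Reagents that add atoms: dioxygen, O=O
Why: Schenck ene reaction of singlet oxygen, then phosphine reduction of the hydroperoxide: only the electron-rich trisubstituted alkene reacts, and abstraction of an allylic hydrogen from C5 moves the double bond to C5=C6 with (E) geometry and places oxygen on C7; the regioisomer from methyl-hydrogen abstraction is expected alongside and is separated at the diol stage.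

Step 6
Reactants: 7 (2E)-1-(2,4,5-trihydroxy-3-iodophenyl)-3-phenylprop-2-en-1-one; 10 (5E)-3,7-dimethylocta-1,5-diene-3,7-diol
Product: 11 (2E)-1-{3-[(1E,5E)-3,7-dihydroxy-3,7-dimethylocta-1,5-dien-1-yl]-2,4,5-trihydroxyphenyl}-3-phenylprop-2-en-1-one (racemic at the carbinol carbon)
Conditions: Pd(OAc)2 (5 mol%), n-Bu4NCl, NaHCO3, degassed DMF, 50 °C, Ar, dark; work-up at pH 7
Reagents that add atoms: none
Why: Mizoroki–Heck coupling under ligand-free phase-transfer conditions, in which the aryl–Pd species adds to the unhindered terminal vinyl group of 10 (aryl to CH2) and, as the carbinol carbon has no hydrogen, β-hydride elimination can only give the (E)-styryl tertiary alcohol; the 1,2-disubstituted alkenes of 10 and of the chalcone insert far more slowly, and the weak base and low temperature are chosen to keep the carbinol un-ionised.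

Step 7
Reactants: 11 (2E)-1-{3-[(1E,5E)-3,7-dihydroxy-3,7-dimethylocta-1,5-dien-1-yl]-2,4,5-trihydroxyphenyl}-3-phenylprop-2-en-1-one
Product: 13 (2E)-1-{(2S)-5,8-dihydroxy-2-[(2E)-4-hydroxy-4-methylpent-2-en-1-yl]-2-methyl-2H-chromen-6-yl}-3-phenylprop-2-en-1-one, via allyl cation 12 (not isolated)
Conditions: chiral BINOL-derived N-triflylphosphoramide (H8-BINOL backbone, 3,3'-bis(2,4,6-triisopropylphenyl); antipode fixed by pilot run), 10 mol%, CH2Cl2/toluene 1:1, −78 to −40 °C, Ar, dark; then Et3N at −78 °C
Reagents that add atoms: none
Why: Proposed new method: the chiral acid protonates the tertiary hydroxyl on the carbon that becomes C2, water leaves, and the 1-aryl-3,3-dialkylallyl cation 12 (the O-protonated vinyl ortho-quinone methide, stabilised by the phenolic oxygens on both carbons ortho to the side chain) is held as a contact ion pair with the chiral phosphoramidate; rotation about the C3–C4 bond, which is a single bond in the quinone methide resonance form, folds the (E)-styryl unit into the s-cis oxatriene, and O–C2 bond formation with return of the proton to the anion closes the pyran. The closest known reaction type is the chiral N-triflylphosphoramide-catalysed dehydrative cyclisation (asymmetric allylic substitution through a chiral contact ion pair) of (E)-2-(3-aryl-3-hydroxybut-1-enyl)phenols to 2-aryl-2-methyl-2H-chromenes; new here are a cationic terminus with two alkyl groups and a polyhydroxylated acylphenol. The ring closes 6-endo-trig at the allyl cation, which in the limit of full proton transfer is a disrotatory oxa-6π electrocyclisation of the hydrogen-bonded 1-oxatriene. The stereocentre C2 is set by the face of the planar C(CH3)(CH2R) terminus that the oxygen attacks, that is by the helical sense of the folded oxatriene, which the 3,3'-aryl pockets of the counter-anion, hydrogen-bonded to the closing 4'-OH and the neighbouring 5'-OH, should control. The step needs ionisation of the styryl carbinol in preference to the isolated tertiary allylic alcohol of the side chain (secured by conjugation with the 2',4'-dioxygenated arene), closure by the 4'-OH and not the 2'-OH (secured by the hydrogen bond of the 2'-OH to the ketone), and closure faster than proton loss from the doubly allylic CH2 (secured by the low temperature).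

**Compound list**
1 | 1-(2,4,5-trihydroxyphenyl)ethanone | CC(=O)c1cc(O)c(O)cc1O | starting material
2 | 1-[2-hydroxy-4,5-bis(methoxymethoxy)phenyl]ethanone | CC(=O)c1cc(OCOC)c(OCOC)cc1O | intermediate
3 | 1-[2-hydroxy-3-iodo-4,5-bis(methoxymethoxy)phenyl]ethanone | CC(=O)c1cc(OCOC)c(OCOC)c(I)c1O | intermediate
4 | benzaldehyde | O=Cc1ccccc1 | starting material
5 | 3-hydroxy-1-[2-hydroxy-3-iodo-4,5-bis(methoxymethoxy)phenyl]-3-phenylpropan-1-one (aldol adduct, racemic, not isolated) | O=C(CC(O)c1ccccc1)c1cc(OCOC)c(OCOC)c(I)c1O | intermediate
6 | (2E)-1-[2-hydroxy-3-iodo-4,5-bis(methoxymethoxy)phenyl]-3-phenylprop-2-en-1-one | O=C(/C=C/c1ccccc1)c1cc(OCOC)c(OCOC)c(I)c1O | intermediate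
7 | (2E)-1-(2,4,5-trihydroxy-3-iodophenyl)-3-phenylprop-2-en-1-one | O=C(/C=C/c1ccccc1)c1cc(O)c(O)c(I)c1O | intermediate
8 | (±)-linalool, 3,7-dimethylocta-1,6-dien-3-ol | C=CC(C)(O)CCC=C(C)C | starting material
9 | (5E)-7-hydroperoxy-3,7-dimethylocta-1,5-dien-3-ol (racemic, not isolated) | C=CC(C)(O)C/C=C/C(C)(C)OO | intermediate
10 | (5E)-3,7-dimethylocta-1,5-diene-3,7-diol (racemic) | C=CC(C)(O)C/C=C/C(C)(C)O | intermediate
11 | (2E)-1-{3-[(1E,5E)-3,7-dihydroxy-3,7-dimethylocta-1,5-dien-1-yl]-2,4,5-trihydroxyphenyl}-3-phenylprop-2-en-1-one (racemic at the carbinol carbon) | CC(C)(O)/C=C/CC(C)(O)/C=C/c1c(O)c(C(=O)/C=C/c2ccccc2)cc(O)c1O | intermediate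
12 | O-protonated vinyl ortho-quinone methide (1-aryl-3,3-dialkylallyl cation, ion-paired with the catalyst anion, not isolated) | CC(C)(O)/C=C/C[C+](C)/C=C/c1c(O)c(C(=O)/C=C/c2ccccc2)cc(O)c1O | intermediate
13 | (2E)-1-{(2S)-5,8-dihydroxy-2-[(2E)-4-hydroxy-4-methylpent-2-en-1-yl]-2-methyl-2H-chromen-6-yl}-3-phenylprop-2-en-1-one | CC(C)(O)/C=C/C[C@@]1(C)C=Cc2c(O)c(C(=O)/C=C/c3ccccc3)cc(O)c2O1 | target

**Step count and risks**
Total steps: 7. Longest linear sequence: 6 steps (steps 1, 2, 3, 4, 6, 7 from compound 1); the diol branch (step 5) joins at step 6.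

Step 7 (Proposed new method). What may go wrong: poor facial selectivity in the ion-pair ring closure, because the two alkyl groups on the cationic terminus differ little; proton loss from the doubly allylic CH2 outrunning closure; ionisation of the second tertiary alcohol. The fallback uses known chemistry and sets out from 11. An achiral acid (PPTS, CH2Cl2, 0 °C) effects the established cyclodehydration of an ortho-hydroxystyryl tertiary carbinol to the 2,2-disubstituted 2H-chromene and should give the racemic chromenyl chalcone F1. Preparative HPLC or SFC on a polysaccharide-carbamate chiral phase then resolves F1, and the (S)-enantiomer, assigned by electronic circular dichroism against calculation, is 13.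

Step 6. What may go wrong: oxidation of the unprotected hydroxyquinol by Pd(II) or traces of air in base; reduction of the C–I bond; phenoxide-assisted loss of hydroxide from the new carbinol, followed by uncontrolled racemic ring closure in the warm basic mixture. The fallback sets out from 7. Peracetylation (Ac2O, pyridine, DMAP) gives (2E)-1-(2,4,5-triacetoxy-3-iodophenyl)-3-phenylprop-2-en-1-one F2. The same Heck coupling with 10 should give the coupled triacetate F3, which has no free phenol and so can neither be oxidised nor push out the hydroxyl. Methanolysis of the three aryl acetates (K2CO3, degassed MeOH, 0 °C, pH 7 quench) returns to 11.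

Step 5. What may go wrong: poor regioselectivity of hydrogen abstraction in the ene reaction (methyl against methylene), so that much material is diverted and the two diols must be separated. The fallback sets out from 8 and transposes an epoxide into the allylic alcohol. Buffered epoxidation of the trisubstituted alkene (mCPBA, NaHCO3, CH2Cl2, 0 °C) gives 6,7-epoxylinalool F4. Sodium phenylselenide (PhSeSePh, NaBH4, EtOH) opens the epoxide at the secondary carbon to the hydroxy selenide F5. H2O2 in THF oxidises it to the selenoxide F6, whose syn-elimination away from the carbinol carbon should give 10 regio- and (E)-selectively.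

**Further compounds**
F1 | step 7 | racemic (2E)-1-{5,8-dihydroxy-2-[(2E)-4-hydroxy-4-methylpent-2-en-1-yl]-2-methyl-2H-chromen-6-yl}-3-phenylprop-2-en-1-one | CC(C)(O)/C=C/CC1(C)C=Cc2c(O)c(C(=O)/C=C/c3ccccc3)cc(O)c2O1
F2 | step 6 | (2E)-1-(2,4,5-triacetoxy-3-iodophenyl)-3-phenylprop-2-en-1-one | O=C(/C=C/c1ccccc1)c1cc(OC(C)=O)c(OC(C)=O)c(I)c1OC(C)=O
F3 | step 6 | (2E)-1-{2,4,5-triacetoxy-3-[(1E,5E)-3,7-dihydroxy-3,7-dimethylocta-1,5-dien-1-yl]phenyl}-3-phenylprop-2-en-1-one | CC(C)(O)/C=C/CC(C)(O)/C=C/c1c(OC(C)=O)c(C(=O)/C=C/c2ccccc2)cc(OC(C)=O)c1OC(C)=O
F4 | step 5 | 5-(3,3-dimethyloxiran-2-yl)-3-methylpent-1-en-3-ol (6,7-epoxylinalool) | C=CC(C)(O)CCC1OC1(C)C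
F5 | step 5 | 3,7-dimethyl-6-(phenylselanyl)oct-1-ene-3,7-diol | C=CC(C)(O)CCC([Se]c1ccccc1)C(C)(C)O
F6 | step 5 | 3,7-dimethyl-6-(phenylseleninyl)oct-1-ene-3,7-diol (selenoxide, not isolated) | C=CC(C)(O)CCC([Se](=O)c1ccccc1)C(C)(C)O
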